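- Slowness is the first thing I test on E: with Z as charged, the forward step E + Z → G + J alone gives E a half-life of 7.60 s, shorter than the 20 s of Friday's flask, and E need not fall to half, since the way back is not counted. I therefore ask how far this reversible step can go before I ask how fast it goes.

    E + J → E.J (k1 = 2.0 /M/s)
    E + Z ⇌ G + J (K2 = 0.074, k2 = 2.6 /M/s)
    E + L → E.L (k3 = 41 /M/s)

| flask | E | Z | L | remark | time |
|---|---|---|---|---|---|
| Tuesday's | 27 mM | 35.1 mM | 2.70 mM | one stirred flow tank at steady state, fed with the mixture as stated, mean residence time 20 s |  |
| Wednesday's | 27 mM | 35.1 mM (fed, over 16.0 s) | 2.70 mM | all but Z at the start; Z goes in evenly over 16.0 s, the run ends at 20 s | 20 s |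
| Monday's | 27 mM | 35.1 mM | 2.70 mM | a single well-mixed tank run continuously and read at steady state, 100 s in it on average |  |
| Friday's | 27 mM | 35.1 mM | 2.70 mM | a closed flask charged with all of it at once and left for 20 s | 20 s |

- the stated concentrations are those of everything mixed, before any reaction; amounts are the same in each set-up
- the feed brings no volume worth counting
- run time (Wednesday's): 20 s

1. the set-up with the highest amount of G at the outlet or at the end, in percent of the E put in ("none" if the first two lie within 2 percentage points) (Tuesday's / Wednesday's / Monday's / Friday's / none)
2. amount of G at the outlet or at the end, in percent of the E put in, Tuesday's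
3. amount of G at the outlet or at the end, in percent of the E put in, Wednesday's
4. amount of G at the outlet or at the end, in percent of the E put in, Monday's
5. amount of G at the outlet or at the end, in percent of the E put in, Friday's

- L reacts first. With E as charged, L has a half-life of 0.626 s, far shorter than the half-life of E by the step to G. I therefore take 2.70 mM off E before reckoning and leave E′ = 24.3 mM to meet Z at 35.1 mM.

- My first way is iteration. Let x be the G formed, which equals the J formed while E + J is ignored, and let K = 0.074, so that x = sqrt(K(E′ − x)(Z − x)). Putting the undiminished charges in gives 7.94 mM, but this first round cheats, because it spends no E or Z on the G it forms. Going round again gives 5.73 mM, then 6.35 mM, then 6.18 mM, and the rounds swing above and below their limit.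

- My second way solves the same balance as an exact quadratic and gives 6.22 mM, which lies between the last two rounds. I trust it. Divided by the E put in, it gives the reversible ceiling, the G yield under thermodynamic control once L has taken its share and with no J removed: 23.0 %.

- E + J → E.J lifts G above that ceiling by taking J away. With E as charged, J has a half-life of 12.8 s by this step, which is shorter than the 100 s on average in Monday's tank. Monday's residence time is also longer than the 20 s of the other set-ups, so I put Monday's highest.

- The forecast gives 23.4 % for Tuesday's, 24.5 % for Wednesday's, 29.4 % for Monday's and 25.3 % for Friday's, and it names Monday's, with G “creeping up only as the E + J step drains J”.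

- The simulation gives 23.4 % for Tuesday's, 24.7 % for Wednesday's, 29.4 % for Monday's and 26.0 % for Friday's, so Monday's stands highest. With the step from E + J to E.J struck out, Monday's reads 22.6 %, against the ceiling of 23.0 %. Friday's G stands 3 percentage points above the ceiling, with E.J at 10.9 % of the E charged, while Monday's G stands 6.4 points above it, with E.J at 20.2 %.

The constants used here were set for the occasion; the result is computed.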